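**Plan**
- Enabling feature: in the cyclohexene core (C1 bearing CH3, C1=C2, C3 aryl, C4 aroyl, C5 aryl, C6H2) the ketone carbonyl hangs on C4. In an open chain C4=C5 is therefore the α,β-bond of an aryl enone and C3, next to C4, can be a ketone carbon. Aryl transfer to C5 then leaves a C4 enolate that closes the six-membered ring on the C3 carbonyl.
- Cuts, in retrosynthetic order: eight O–MOM bonds; chalcone Cα=Cβ; aryl–acetyl bond (carried as aryl–Br); C1–CH3; C3–H together with the C1 enol oxygen (back to a 3-aryl-cyclohex-2-enone); C5–aryl and C3–C4 in one operation; C4=C5; C3–aryl.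
- Forward: 1-bromo-2,4-bis(methoxymethoxy)benzene supplies the C5 boronic acid (bromine–lithium exchange) and the C3 aryl ketone (deprotonation between its two ether groups). Resorcinol supplies the aroyl ring through C2 lithiation, 3-methylbutanal addition and ring bromination. Dimethyl 3-oxopentanedioate supplies C5–C6–C1–C2–C3 through a desymmetrising lactonisation. The chain is joined, the only carbocycle closes in step 15, then enone → enol triflate → methyl → acetyl → chalcone → free phenols.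
- Stereochemistry: C5 (S) from (R)-BINAP on rhodium; C4 (R) from the closed aldol transition state, trans to the C5 aryl; C3 (S) from copper hydride delivery anti to the C4 aroyl; the three (E)-alkenes from Burgess elimination, Wittig reaction and Claisen–Schmidt condensation.

Key step: step 15

Remark: ring locants C1–C6 as defined above are used for all carbocyclic compounds and MOMO = methoxymethoxy. The C3 aryl carries bromine in place of its acyl group until step 19, because an aryl ketal can neither be made nor hydrolysed selectively beside aryl MOM ethers. The hydroxy ketone of step 12 is drawn open-chain although it may equilibrate with a cyclic hemiketal.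

**Route**

Step 1
Reactants: 1 4-bromobenzene-1,3-diol
Product: 2 1-bromo-2,4-bis(methoxymethoxy)benzene
Conditions: NaH, MOMCl, DMF, 0 °C → rt
Reagents that add atoms: chloromethyl methyl ether, COCCl
Why: Williamson-type O-alkylation of both phenoxides gives base-stable MOM ethers that later direct metalation.

Step 2
Reactants: 2 1-bromo-2,4-bis(methoxymethoxy)benzene
Product: 5 [2,4-bis(methoxymethoxy)phenyl]boronic acid, via 2,4-bis(methoxymethoxy)phenyllithium 3 (not isolated), via lithium aryltriisopropoxyborate 4 (not isolated)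
Conditions: n-BuLi, THF, −78 °C; B(Oi-Pr)3, −78 °C → rt; aq NH4Cl
Reagents that add atoms: triisopropyl borate, CC(C)OB(OC(C)C)OC(C)C; water, O
Why: Bromine–lithium exchange is faster than any deprotonation at −78 °C, and borylation of the aryllithium followed by mild hydrolysis is the standard arylboronic acid synthesis.

Step 3
Reactants: 6 benzene-1,3-diol (resorcinol)
Product: 7 1,3-bis(methoxymethoxy)benzene
Conditions: NaH, MOMCl, DMF, 0 °C → rt
Reagents that add atoms: chloromethyl methyl ether, COCCl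
Why: Williamson-type O-alkylation of both phenoxides installs the two ether groups that direct the lithiation of step 4.

Step 4
Reactants: 7 1,3-bis(methoxymethoxy)benzene; 8 3-methylbutanal
Product: 10 1-[2,6-bis(methoxymethoxy)phenyl]-3-methylbutan-1-ol (racemic), via 2,6-bis(methoxymethoxy)phenyllithium 9 (not isolated)
Conditions: n-BuLi, THF, 0 °C; 8, −78 → 0 °C; aq NH4Cl
Reagents that add atoms: none
Why: Directed ortho-metalation removes the hydrogen flanked by the two OMOM groups, and 1,2-addition of the aryllithium to the aldehyde gives a carbinol whose stereocentre is removed in step 6.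

Step 5
Reactants: 10 1-[2,6-bis(methoxymethoxy)phenyl]-3-methylbutan-1-ol
Product: 11 1-[3-bromo-2,6-bis(methoxymethoxy)phenyl]-3-methylbutan-1-ol (racemic)
Conditions: NBS (1.0 equiv), MeCN, 0 °C, dark
Reagents that add atoms: N-bromosuccinimide, O=C1CCC(=O)N1Br
Why: Electrophilic aromatic bromination goes to the position ortho to one OMOM and para to the other (the two such positions are equivalent, the third free position is meta to both), and the first bromine deactivates the ring against a second substitution.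

Step 6
Reactants: 11 1-[3-bromo-2,6-bis(methoxymethoxy)phenyl]-3-methylbutan-1-ol
Product: 13 1-bromo-2,4-bis(methoxymethoxy)-3-[(E)-3-methylbut-1-en-1-yl]benzene, via benzylic sulfamate salt 12 (not isolated)
Conditions: MeO2CN(−)SO2N(+)Et3 (Burgess reagent), toluene, 70 °C
Reagents that add atoms: none
Why: Burgess dehydration of the benzylic sulfamate can only eliminate toward the adjacent CH2 and should give the conjugated (E)-alkene without acid that would strip the MOM ethers.

Step 7
Reactants: 13 1-bromo-2,4-bis(methoxymethoxy)-3-[(E)-3-methylbut-1-en-1-yl]benzene; 14 2-chloro-N-methoxy-N-methylacetamide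
Product: 17 2-chloro-1-{2,4-bis(methoxymethoxy)-3-[(E)-3-methylbut-1-en-1-yl]phenyl}ethan-1-one, via alkenyl-substituted aryllithium 15 (not isolated), via lithium hemiaminal adduct 16 (not isolated)
Conditions: n-BuLi, THF, −78 °C; 14, −78 °C; aq NH4Cl
Reagents that add atoms: none
Why: Bromine–lithium exchange followed by Weinreb ketone synthesis, in which the chelated tetrahedral adduct prevents over-addition and the α-chloride is untouched at −78 °C.

Step 8
Reactants: 17 2-chloro-1-{2,4-bis(methoxymethoxy)-3-[(E)-3-methylbut-1-en-1-yl]phenyl}ethan-1-one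
Product: 19 1-{2,4-bis(methoxymethoxy)-3-[(E)-3-methylbut-1-en-1-yl]phenyl}-2-(triphenylphosphoranylidene)ethan-1-one, via acylmethylphosphonium chloride 18 (not isolated)
Conditions: PPh3, toluene, 80 °C; then 1 M NaOH, CH2Cl2, rt
Reagents that add atoms: triphenylphosphine, c1ccc(cc1)P(c1ccccc1)c1ccccc1
Why: SN2 quaternisation of the phosphine by the α-chloro ketone and deprotonation give an isolable stabilised acyl ylide (Wittig reagent synthesis).

Step 9
Reactants: 20 dimethyl 3-oxopentanedioate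
Product: 21 dimethyl 2,2'-(1,3-dioxolane-2,2-diyl)diacetate
Conditions: HOCH2CH2OH, TsOH·H2O (cat.), toluene, reflux (Dean–Stark)
Reagents that add atoms: ethylene glycol, OCCO
Why: Acid-catalysed ketalisation with azeotropic removal of water masks the central ketone (the future C1) and suppresses 1,3-dicarbonyl chemistry.

Step 10
Reactants: 21 dimethyl 2,2'-(1,3-dioxolane-2,2-diyl)diacetate
Product: 22 2,2'-(1,3-dioxolane-2,2-diyl)di(ethan-1-ol)
Conditions: LiAlH4, THF, 0 °C → rt; H2O, aq NaOH
Reagents that add atoms: none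
Why: Hydride reduction of both esters to primary alcohols leaves the ketal untouched.

Step 11
Reactants: 22 2,2'-(1,3-dioxolane-2,2-diyl)di(ethan-1-ol)
Product: 25 1,4,8-trioxaspiro[4.5]decan-7-one, via hydroxy aldehyde 23 (not isolated), via lactol 24 (not isolated)
Conditions: TEMPO (cat.), PhI(OAc)2, CH2Cl2, rt
Reagents that add atoms: none
Why: Oxoammonium-mediated oxidative lactonisation of a 1,5-diol, in which the first-formed hydroxy aldehyde closes to a six-membered lactol that is oxidised before the second alcohol, so the symmetric diol is desymmetrised without protecting groups.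

Step 12
Reactants: 2 1-bromo-2,4-bis(methoxymethoxy)benzene; 25 1,4,8-trioxaspiro[4.5]decan-7-one
Product: 28 1-[3-bromo-2,6-bis(methoxymethoxy)phenyl]-2-[2-(2-hydroxyethyl)-1,3-dioxolan-2-yl]ethan-1-one, via 3-bromo-2,6-bis(methoxymethoxy)phenyllithium 26 (not isolated), via lithium lactolate 27 (not isolated)
Conditions: LiN(i-Pr)2, THF, −78 °C; 25, −78 °C; aq NH4Cl
Reagents that add atoms: none
Why: Directed ortho-metalation with a lithium amide removes the hydrogen between the two OMOM groups and leaves the C–Br bond alone (lithium ends meta to bromine, so no aryne can form), then acyl substitution on the lactone gives a tetrahedral lithium lactolate that survives at −78 °C and collapses only on work-up, so a single aryl group is delivered and the C3–aryl bond is made.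

Step 13
Reactants: 28 1-[3-bromo-2,6-bis(methoxymethoxy)phenyl]-2-[2-(2-hydroxyethyl)-1,3-dioxolan-2-yl]ethan-1-one
Product: 29 (2-{2-[3-bromo-2,6-bis(methoxymethoxy)phenyl]-2-oxoethyl}-1,3-dioxolan-2-yl)acetaldehyde
Conditions: TEMPO (cat.), PhI(OAc)2, CH2Cl2, rt
Reagents that add atoms: none
Why: Oxoammonium oxidation of the primary alcohol stops at the aldehyde and is non-basic, which spares the β-ketal aldehyde from elimination.

Step 14
Reactants: 29 (2-{2-[3-bromo-2,6-bis(methoxymethoxy)phenyl]-2-oxoethyl}-1,3-dioxolan-2-yl)acetaldehyde; 19 1-{2,4-bis(methoxymethoxy)-3-[(E)-3-methylbut-1-en-1-yl]phenyl}-2-(triphenylphosphoranylidene)ethan-1-one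
Product: 30 (2E)-1-{2,4-bis(MOMO)-3-[(E)-3-methylbut-1-en-1-yl]phenyl}-4-(2-{2-[3-bromo-2,6-bis(MOMO)phenyl]-2-oxoethyl}-1,3-dioxolan-2-yl)but-2-en-1-one
Conditions: toluene, 60 °C
Reagents that add atoms: none
Why: Wittig olefination with a stabilised acyl ylide needs no base, so neither the β-ketal aldehyde nor the ketone is enolised, it reacts only with the aldehyde, and it should give the (E)-enone (C4=C5).

Step 15
Reactants: 30 (2E)-1-{2,4-bis(MOMO)-3-[(E)-3-methylbut-1-en-1-yl]phenyl}-4-(2-{2-[3-bromo-2,6-bis(MOMO)phenyl]-2-oxoethyl}-1,3-dioxolan-2-yl)but-2-en-1-one; 5 [2,4-bis(methoxymethoxy)phenyl]boronic acid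
Product: 31 (3S,4R,5S)-3-[3-bromo-2,6-bis(MOMO)phenyl]-4-{2,4-bis(MOMO)-3-[(E)-3-methylbut-1-en-1-yl]benzoyl}-5-[2,4-bis(MOMO)phenyl]-3-hydroxycyclohexan-1-one ethylene ketal
Conditions: [Rh(OH)((R)-BINAP)]2 (3 mol %), 5 (2.5 equiv), H2O (5 equiv), 1,4-dioxane, 50 °C
Reagents that add atoms: none
Why: Transmetalation of 5 to the hydroxo complex gives an aryl complex of monovalent rhodium that inserts the (E)-enone, bonding the aryl to C5 and leaving an oxa-π-allyl (Z)-enolate at C4, which adds to the C3 ketone before water cleaves the rhodium aldolate and returns the hydroxo complex. The closest known reaction type is this same rhodium–BINAP arylative aldol cyclisation of enones carrying a tethered ketone, an extension of the Hayashi–Miyaura addition. The carbocycle closes in a 6-(enolexo)-exo-trig mode through a chair-like Zimmerman–Traxler array with rhodium bridging both oxygens. C5 is controlled by the ligand, since by the accepted quadrant model (R)-BINAP delivers the aryl to the α-re face of an (E)-enone, which is 5S here; C4 is controlled by the chair with the C5 aryl equatorial, which places the aroyl trans to it; C3 is controlled by the same chair, with the bulky aryl equatorial and the rhodium-bound oxygen axial and cis to the aroyl, and this centre is erased in step 16. The step needs chemoselectivity (aryl transfer to the enone only, carbonyl addition faster than protonation of the enolate, no elimination of the β-ketal), and this should be secured by the single conjugate acceptor in 30, the six-atom tether, a C–Br bond inert to monovalent rhodium, the base-free hydroxo catalyst and the small amount of water. A cod-free catalyst is chosen so that no achiral rhodium–diene species competes.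

Step 16
Reactants: 31 (3S,4R,5S)-3-[3-bromo-2,6-bis(MOMO)phenyl]-4-{2,4-bis(MOMO)-3-[(E)-3-methylbut-1-en-1-yl]benzoyl}-5-[2,4-bis(MOMO)phenyl]-3-hydroxycyclohexan-1-one ethylene ketal
Product: 33 (4R,5S)-3-[3-bromo-2,6-bis(MOMO)phenyl]-4-{2,4-bis(MOMO)-3-[(E)-3-methylbut-1-en-1-yl]benzoyl}-5-[2,4-bis(MOMO)phenyl]cyclohex-2-en-1-one, via β-hydroxy ketone 32 (not isolated)
Conditions: TsOH·H2O (cat.), acetone/H2O, rt → 40 °C
Reagents that add atoms: water, O
Why: Acid-catalysed ketal hydrolysis followed by dehydration of the tertiary benzylic β-hydroxy ketone (aldol condensation type) should give the conjugated C2=C3 enone, because the unhindered ring ketone enolises toward C2 far faster than the twisted aroyl ketone toward C4, under conditions that aryl MOM ethers tolerate and with C4 staying trans to the C5 aryl, which is also the expected thermodynamic arrangement.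

Step 17
Reactants: 33 (4R,5S)-3-[3-bromo-2,6-bis(MOMO)phenyl]-4-{2,4-bis(MOMO)-3-[(E)-3-methylbut-1-en-1-yl]benzoyl}-5-[2,4-bis(MOMO)phenyl]cyclohex-2-en-1-one
Product: 35 (3S,4R,5S)-3-[3-bromo-2,6-bis(MOMO)phenyl]-4-{2,4-bis(MOMO)-3-[(E)-3-methylbut-1-en-1-yl]benzoyl}-5-[2,4-bis(MOMO)phenyl]cyclohex-1-en-1-yl trifluoromethanesulfonate, via dimethylphenylsilyl enol ether 34 (not isolated)
Conditions: [(Ph3P)CuH]6 (cat.), PhMe2SiH, toluene, rt; then CsF, PhNTf2, DME, rt
Reagents that add atoms: N-phenylbis(trifluoromethanesulfonimide), O=S(=O)(N(c1ccccc1)S(=O)(=O)C(F)(F)F)C(F)(F)F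
Why: Copper hydride-catalysed 1,4-hydrosilylation gives the regiodefined C1=C2 silyl enol ether, which fluoride and PhNTf2 convert into the enol triflate (conjugate reduction with enolate triflation); hydride should reach C3 on the face opposite the vicinal C4 aroyl, held pseudoaxial by allylic strain with the C3 aryl, so that H ends trans and the aryl cis to the aroyl (3S), while the styrenyl alkene, the aryl bromide and the hindered aroyl ketone are not reduced.

Step 18
Reactants: 35 (3S,4R,5S)-3-[3-bromo-2,6-bis(MOMO)phenyl]-4-{2,4-bis(MOMO)-3-[(E)-3-methylbut-1-en-1-yl]benzoyl}-5-[2,4-bis(MOMO)phenyl]cyclohex-1-en-1-yl trifluoromethanesulfonate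
Product: 36 (3S,4R,5S)-3-[3-bromo-2,6-bis(MOMO)phenyl]-4-{2,4-bis(MOMO)-3-[(E)-3-methylbut-1-en-1-yl]benzoyl}-5-[2,4-bis(MOMO)phenyl]-1-methylcyclohex-1-ene
Conditions: MeZnCl, Pd(PPh3)4 (cat.), THF, rt
Reagents that add atoms: methylzinc chloride, C[Zn]Cl
Why: Negishi coupling, in which zerovalent palladium inserts into the alkenyl triflate at room temperature far faster than into the electron-rich ortho-alkoxy aryl bromide and the organozinc does not add to the ketone, fixes the alkene at C1=C2.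

Step 19
Reactants: 36 (3S,4R,5S)-3-[3-bromo-2,6-bis(MOMO)phenyl]-4-{2,4-bis(MOMO)-3-[(E)-3-methylbut-1-en-1-yl]benzoyl}-5-[2,4-bis(MOMO)phenyl]-1-methylcyclohex-1-ene
Product: 38 (3S,4R,5S)-3-[3-acetyl-2,6-bis(MOMO)phenyl]-4-{2,4-bis(MOMO)-3-[(E)-3-methylbut-1-en-1-yl]benzoyl}-5-[2,4-bis(MOMO)phenyl]-1-methylcyclohex-1-ene, via 1-ethoxyvinyl arene 37 (not isolated)
Conditions: Bu3Sn[C(OEt)=CH2], Pd(PPh3)4 (cat.), toluene, 100 °C; then 1 M HCl, THF, rt
Reagents that add atoms: tributyl(1-ethoxyvinyl)stannane, CCCC[Sn](CCCC)(CCCC)C(=C)OCC; water, O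
Why: Stille coupling of the aryl bromide with a masked acetyl anion followed by brief hydrolysis of the enol ether unveils the methyl ketone under acid too mild to cleave aryl MOM ethers.

Step 20
Reactants: 39 2,4-dihydroxybenzaldehyde
Product: 40 2,4-bis(methoxymethoxy)benzaldehyde
Conditions: NaH, MOMCl, DMF, 0 °C → rt
Reagents that add atoms: chloromethyl methyl ether, COCCl
Why: O-alkylation of both phenoxides, the sodium salt being needed to alkylate the chelated ortho hydroxyl.

Step 21
Reactants: 38 (3S,4R,5S)-3-[3-acetyl-2,6-bis(MOMO)phenyl]-4-{2,4-bis(MOMO)-3-[(E)-3-methylbut-1-en-1-yl]benzoyl}-5-[2,4-bis(MOMO)phenyl]-1-methylcyclohex-1-ene; 40 2,4-bis(methoxymethoxy)benzaldehyde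
Product: 42 octakis(methoxymethyl) ether of artonin C, via β-hydroxy ketone aldol adduct 41 (not isolated)
Conditions: KOH, EtOH/H2O, rt
Reagents that add atoms: none
Why: Claisen–Schmidt condensation, in which only the methyl ketone enolate can add to the non-enolisable aldehyde and dehydrate to the (E)-chalcone, while C4, the one epimerisable centre, carries an equatorial aroyl and is expected to be retained.

Step 22
Reactants: 42 octakis(methoxymethyl) ether of artonin C
Product: 43 artonin C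
Conditions: 3 M HCl, MeOH/THF, rt → 40 °C
Reagents that add atoms: none
Why: Acid-catalysed acetal solvolysis in methanol, the usual last step for MOM-protected polyhydroxychalcones, should free the eight phenols without touching the three stereocentres or the three alkenes if kept mild and short.

**Compound list**
1 | 4-bromobenzene-1,3-diol (4-bromoresorcinol) | Oc1ccc(Br)c(O)c1 | starting material
2 | 1-bromo-2,4-bis(methoxymethoxy)benzene | COCOc1ccc(Br)c(OCOC)c1 | intermediate
3 | [2,4-bis(methoxymethoxy)phenyl]lithium | [Li]c1ccc(OCOC)cc1OCOC | intermediate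
4 | lithium [2,4-bis(methoxymethoxy)phenyl]tri(propan-2-yloxy)borate | [Li+].CC(C)O[B-](OC(C)C)(OC(C)C)c1ccc(OCOC)cc1OCOC | intermediate
5 | [2,4-bis(methoxymethoxy)phenyl]boronic acid | OB(O)c1ccc(OCOC)cc1OCOC | intermediate
6 | benzene-1,3-diol (resorcinol) | Oc1cccc(O)c1 | starting material
7 | 1,3-bis(methoxymethoxy)benzene | COCOc1cccc(OCOC)c1 | intermediate
8 | 3-methylbutanal | CC(C)CC=O | starting material
9 | [2,6-bis(methoxymethoxy)phenyl]lithium | [Li]c1c(OCOC)cccc1OCOC | intermediate
10 | 1-[2,6-bis(methoxymethoxy)phenyl]-3-methylbutan-1-ol (racemic) | CC(C)CC(O)c1c(OCOC)cccc1OCOC | intermediate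
11 | 1-[3-bromo-2,6-bis(methoxymethoxy)phenyl]-3-methylbutan-1-ol (racemic) | CC(C)CC(O)c1c(OCOC)ccc(Br)c1OCOC | intermediate
12 | triethylammonium salt of the N-(methoxycarbonyl)sulfamate ester of 11 | CC[NH+](CC)CC.COC(=O)[N-]S(=O)(=O)OC(CC(C)C)c1c(OCOC)ccc(Br)c1OCOC | intermediate
13 | 1-bromo-2,4-bis(methoxymethoxy)-3-[(E)-3-methylbut-1-en-1-yl]benzene | COCOc1ccc(Br)c(OCOC)c1/C=C/C(C)C | intermediate
14 | 2-chloro-N-methoxy-N-methylacetamide | CON(C)C(=O)CCl | starting material
15 | {2,4-bis(methoxymethoxy)-3-[(E)-3-methylbut-1-en-1-yl]phenyl}lithium | [Li]c1ccc(OCOC)c(/C=C/C(C)C)c1OCOC | intermediate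
16 | lithium 1-aryl-2-chloro-1-[methoxy(methyl)amino]ethan-1-olate (tetrahedral adduct of 15 and 14) | [Li]OC(CCl)(N(C)OC)c1ccc(OCOC)c(/C=C/C(C)C)c1OCOC | intermediate
17 | 2-chloro-1-{2,4-bis(methoxymethoxy)-3-[(E)-3-methylbut-1-en-1-yl]phenyl}ethan-1-one | O=C(CCl)c1ccc(OCOC)c(/C=C/C(C)C)c1OCOC | intermediate
18 | (2-{2,4-bis(methoxymethoxy)-3-[(E)-3-methylbut-1-en-1-yl]phenyl}-2-oxoethyl)triphenylphosphonium chloride | [Cl-].O=C(C[P+](c1ccccc1)(c1ccccc1)c1ccccc1)c1ccc(OCOC)c(/C=C/C(C)C)c1OCOC | intermediate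
19 | 1-{2,4-bis(methoxymethoxy)-3-[(E)-3-methylbut-1-en-1-yl]phenyl}-2-(triphenylphosphoranylidene)ethan-1-one | O=C(C=P(c1ccccc1)(c1ccccc1)c1ccccc1)c1ccc(OCOC)c(/C=C/C(C)C)c1OCOC | intermediate
20 | dimethyl 3-oxopentanedioate | COC(=O)CC(=O)CC(=O)OC | starting material
21 | dimethyl 2,2'-(1,3-dioxolane-2,2-diyl)diacetate | COC(=O)CC1(CC(=O)OC)OCCO1 | intermediate
22 | 2,2'-(1,3-dioxolane-2,2-diyl)di(ethan-1-ol) | OCCC1(CCO)OCCO1 | intermediate
23 | [2-(2-hydroxyethyl)-1,3-dioxolan-2-yl]acetaldehyde | O=CCC1(CCO)OCCO1 | intermediate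
24 | 1,4,8-trioxaspiro[4.5]decan-7-ol | OC1CC2(CCO1)OCCO2 | intermediate
25 | 1,4,8-trioxaspiro[4.5]decan-7-one | O=C1CC2(CCO1)OCCO2 | intermediate
26 | [3-bromo-2,6-bis(methoxymethoxy)phenyl]lithium | [Li]c1c(OCOC)ccc(Br)c1OCOC | intermediate
27 | lithium 7-[3-bromo-2,6-bis(methoxymethoxy)phenyl]-1,4,8-trioxaspiro[4.5]decan-7-olate | [Li]OC1(c2c(OCOC)ccc(Br)c2OCOC)CC2(CCO1)OCCO2 | intermediate
28 | 1-[3-bromo-2,6-bis(methoxymethoxy)phenyl]-2-[2-(2-hydroxyethyl)-1,3-dioxolan-2-yl]ethan-1-one | OCCC1(CC(=O)c2c(OCOC)ccc(Br)c2OCOC)OCCO1 | intermediate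
29 | (2-{2-[3-bromo-2,6-bis(methoxymethoxy)phenyl]-2-oxoethyl}-1,3-dioxolan-2-yl)acetaldehyde | O=CCC1(CC(=O)c2c(OCOC)ccc(Br)c2OCOC)OCCO1 | intermediate
30 | (2E)-1-{2,4-bis(MOMO)-3-[(E)-3-methylbut-1-en-1-yl]phenyl}-4-(2-{2-[3-bromo-2,6-bis(MOMO)phenyl]-2-oxoethyl}-1,3-dioxolan-2-yl)but-2-en-1-one | O=C(/C=C/CC1(CC(=O)c2c(OCOC)ccc(Br)c2OCOC)OCCO1)c1ccc(OCOC)c(/C=C/C(C)C)c1OCOC | intermediate
31 | (3S,4R,5S)-3-[3-bromo-2,6-bis(MOMO)phenyl]-4-{2,4-bis(MOMO)-3-[(E)-3-methylbut-1-en-1-yl]benzoyl}-5-[2,4-bis(MOMO)phenyl]-3-hydroxycyclohexan-1-one ethylene ketal (OH cis to aroyl, aroyl trans to C5 aryl) | C12(OCCO1)C[C@@](O)(c3c(OCOC)ccc(Br)c3OCOC)[C@H](C(=O)c3ccc(OCOC)c(/C=C/C(C)C)c3OCOC)[C@@H](c3ccc(OCOC)cc3OCOC)C2 | intermediate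
32 | (3S,4R,5S)-3-[3-bromo-2,6-bis(MOMO)phenyl]-4-{2,4-bis(MOMO)-3-[(E)-3-methylbut-1-en-1-yl]benzoyl}-5-[2,4-bis(MOMO)phenyl]-3-hydroxycyclohexan-1-one | O=C1C[C@@](O)(c2c(OCOC)ccc(Br)c2OCOC)[C@H](C(=O)c2ccc(OCOC)c(/C=C/C(C)C)c2OCOC)[C@@H](c2ccc(OCOC)cc2OCOC)C1 | intermediate
33 | (4R,5S)-3-[3-bromo-2,6-bis(MOMO)phenyl]-4-{2,4-bis(MOMO)-3-[(E)-3-methylbut-1-en-1-yl]benzoyl}-5-[2,4-bis(MOMO)phenyl]cyclohex-2-en-1-one | O=C1C=C(c2c(OCOC)ccc(Br)c2OCOC)[C@H](C(=O)c2ccc(OCOC)c(/C=C/C(C)C)c2OCOC)[C@@H](c2ccc(OCOC)cc2OCOC)C1 | intermediate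
34 | dimethyl(phenyl)silyl enol ether of the (3S,4R,5S)-3,4,5-trisubstituted cyclohexanone (C1=C2, silyloxy on C1) | C[Si](C)(c1ccccc1)OC1=C[C@H](c2c(OCOC)ccc(Br)c2OCOC)[C@H](C(=O)c2ccc(OCOC)c(/C=C/C(C)C)c2OCOC)[C@@H](c2ccc(OCOC)cc2OCOC)C1 | intermediate
35 | (3S,4R,5S)-3-[3-bromo-2,6-bis(MOMO)phenyl]-4-{2,4-bis(MOMO)-3-[(E)-3-methylbut-1-en-1-yl]benzoyl}-5-[2,4-bis(MOMO)phenyl]cyclohex-1-en-1-yl trifluoromethanesulfonate | O=S(=O)(OC1=C[C@H](c2c(OCOC)ccc(Br)c2OCOC)[C@H](C(=O)c2ccc(OCOC)c(/C=C/C(C)C)c2OCOC)[C@@H](c2ccc(OCOC)cc2OCOC)C1)C(F)(F)F | intermediate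
36 | (3S,4R,5S)-3-[3-bromo-2,6-bis(MOMO)phenyl]-4-{2,4-bis(MOMO)-3-[(E)-3-methylbut-1-en-1-yl]benzoyl}-5-[2,4-bis(MOMO)phenyl]-1-methylcyclohex-1-ene | CC1=C[C@H](c2c(OCOC)ccc(Br)c2OCOC)[C@H](C(=O)c2ccc(OCOC)c(/C=C/C(C)C)c2OCOC)[C@@H](c2ccc(OCOC)cc2OCOC)C1 | intermediate
37 | (3S,4R,5S)-3-[3-(1-ethoxyethenyl)-2,6-bis(MOMO)phenyl]-4-{2,4-bis(MOMO)-3-[(E)-3-methylbut-1-en-1-yl]benzoyl}-5-[2,4-bis(MOMO)phenyl]-1-methylcyclohex-1-ene | CC1=C[C@H](c2c(OCOC)ccc(C(=C)OCC)c2OCOC)[C@H](C(=O)c2ccc(OCOC)c(/C=C/C(C)C)c2OCOC)[C@@H](c2ccc(OCOC)cc2OCOC)C1 | intermediate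
38 | (3S,4R,5S)-3-[3-acetyl-2,6-bis(MOMO)phenyl]-4-{2,4-bis(MOMO)-3-[(E)-3-methylbut-1-en-1-yl]benzoyl}-5-[2,4-bis(MOMO)phenyl]-1-methylcyclohex-1-ene | CC1=C[C@H](c2c(OCOC)ccc(C(C)=O)c2OCOC)[C@H](C(=O)c2ccc(OCOC)c(/C=C/C(C)C)c2OCOC)[C@@H](c2ccc(OCOC)cc2OCOC)C1 | intermediate
39 | 2,4-dihydroxybenzaldehyde | O=Cc1ccc(O)cc1O | starting material
40 | 2,4-bis(methoxymethoxy)benzaldehyde | O=Cc1ccc(OCOC)cc1OCOC | intermediate
41 | aldol adduct of 38 and 40: the acetyl group extended to 3-[2,4-bis(MOMO)phenyl]-3-hydroxypropanoyl (both carbinol epimers) | CC1=C[C@H](c2c(OCOC)ccc(C(=O)CC(O)c3ccc(OCOC)cc3OCOC)c2OCOC)[C@H](C(=O)c2ccc(OCOC)c(/C=C/C(C)C)c2OCOC)[C@@H](c2ccc(OCOC)cc2OCOC)C1 | intermediate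
42 | octakis(methoxymethyl) ether of artonin C | CC1=C[C@H](c2c(OCOC)ccc(C(=O)/C=C/c3ccc(OCOC)cc3OCOC)c2OCOC)[C@H](C(=O)c2ccc(OCOC)c(/C=C/C(C)C)c2OCOC)[C@@H](c2ccc(OCOC)cc2OCOC)C1 | intermediate
43 | artonin C, (3S,4R,5S); C3 aryl cis to C4 aroyl, C4 aroyl trans to C5 aryl | CC1=C[C@H](c2c(O)ccc(C(=O)/C=C/c3ccc(O)cc3O)c2O)[C@H](C(=O)c2ccc(O)c(/C=C/C(C)C)c2O)[C@@H](c2ccc(O)cc2O)C1 | target

**Totals**
Total step count: 22.
Longest linear sequence: 14 steps (steps 3–8, 14–19, 21 and 22 from resorcinol).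

**Steps most likely to fail**

Step 15. The risk is that protonation of the rhodium enolate (or protodeboronation of 5) outruns carbonyl addition at the twisted, doubly ortho-substituted aryl ketone, so that the chain is arylated but the ring does not close; reversal of the aldolate is the related failure. The fallback is an aprotic titanium-enolate relay that sets out from 30 and from aryllithium 3, made from 2 as in step 2. Transmetalation of 3 with ClTi(Oi-Pr)3 in THF should give [2,4-bis(methoxymethoxy)phenyl]titanium triisopropoxide F1. With [Rh(OH)((R)-BINAP)]2 in dry THF at 20 °C, F1 should transfer its aryl to C5 of 30 under the same ligand control and leave the titanium (Z)-enolate F2. No proton source can intercept F2, and its Lewis-acidic metal activates the hindered ketone for the same 6-(enolexo)-exo-trig closure to titanium aldolate F3. Aqueous NH4Cl work-up comes back to the route at 31.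

Step 17. The risk is slow or poorly face-selective hydride transfer to the β,β-disubstituted C3, because in the diaxial conformer the C5 aryl lies on the face the hydride must use. A second risk is proton exchange between the fluoride-generated enolate and the acidic C4–H before O-sulfonylation. The fallback replaces substrate control by reagent control and sets out from 33. A chiral bisphosphine–copper hydride (CuCl, NaOt-Bu, the p-Tol-BINAP enantiomer whose preferred face is the one anti to the C4 aroyl, Ph2SiH2, toluene, 0 °C) should deliver hydride to C3 and give diphenylsilyl enol ether F4. n-C4F9SO2F with catalytic n-Bu4N[Ph3SiF2] should convert F4 into alkenyl nonaflate F5 while the free enolate stays at catalytic concentration. Negishi methylation of F5 (MeZnCl, Pd(PPh3)4, THF) comes back to the route at 36.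

Step 22. The risk is over-reaction under Brønsted acid once phenols are free: ketalisation of the C4 carbonyl by the flanking ortho phenols, cyclisation of the 2′-hydroxychalcone to a flavanone or flavylium ion, and slow loss of the chelated MOM groups that prolongs exposure. The fallback is a silyl-transfer deprotection without protic acid and sets out from 42. TMSOTf and 2,2′-bipyridyl in MeCN at 0 °C should convert each aryl MOM ether into an aryl trimethylsilyl ether, the methoxymethyl unit leaving on the bipyridine nitrogen, to give octakis(trimethylsilyl) ether F6. No phenol is free in F6 while a Lewis acid is present. Methanol at rt then cleaves the eight Si–O bonds and comes back to the route at 43.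

**Further compounds**
F1 | step 15 | [2,4-bis(methoxymethoxy)phenyl]titanium triisopropoxide | CC(C)O[Ti](OC(C)C)(OC(C)C)c1ccc(OCOC)cc1OCOC
F2 | step 15 | triisopropoxytitanium (Z)-enolate of the C5-arylated (5S) open-chain ketone | CC(C)O[Ti](OC(C)C)(OC(C)C)O/C(=C\[C@@H](c1ccc(OCOC)cc1OCOC)CC1(CC(=O)c2c(OCOC)ccc(Br)c2OCOC)OCCO1)c1ccc(OCOC)c(/C=C/C(C)C)c1OCOC
F3 | step 15 | triisopropoxytitanium aldolate of 31 | C12(OCCO1)C[C@@](O[Ti](OC(C)C)(OC(C)C)OC(C)C)(c3c(OCOC)ccc(Br)c3OCOC)[C@H](C(=O)c3ccc(OCOC)c(/C=C/C(C)C)c3OCOC)[C@@H](c3ccc(OCOC)cc3OCOC)C2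
F4 | step 17 | diphenylsilyl enol ether of the (3S,4R,5S)-cyclohexanone (C1=C2) | [SiH](c1ccccc1)(c1ccccc1)OC1=C[C@H](c2c(OCOC)ccc(Br)c2OCOC)[C@H](C(=O)c2ccc(OCOC)c(/C=C/C(C)C)c2OCOC)[C@@H](c2ccc(OCOC)cc2OCOC)C1
F5 | step 17 | (3S,4R,5S)-cyclohex-1-en-1-yl nonafluorobutane-1-sulfonate analogue of 35 | O=S(=O)(OC1=C[C@H](c2c(OCOC)ccc(Br)c2OCOC)[C@H](C(=O)c2ccc(OCOC)c(/C=C/C(C)C)c2OCOC)[C@@H](c2ccc(OCOC)cc2OCOC)C1)C(F)(F)C(F)(F)C(F)(F)C(F)(F)F
F6 | step 22 | octakis(trimethylsilyl) ether of artonin C | CC1=C[C@H](c2c(O[Si](C)(C)C)ccc(C(=O)/C=C/c3ccc(O[Si](C)(C)C)cc3O[Si](C)(C)C)c2O[Si](C)(C)C)[C@H](C(=O)c2ccc(O[Si](C)(C)C)c(/C=C/C(C)C)c2O[Si](C)(C)C)[C@@H](c2ccc(O[Si](C)(C)C)cc2O[Si](C)(C)C)C1
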